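**Assumption:** the target SMILES has no stereocentre and no configured axis, and the biaryl axis (ortho groups H, OAr, OH, ring O) is taken as freely rotating; the compound is therefore made as the achiral molecule drawn and no stereocontrol is needed.

**Retrosynthetic overview**
- Coumarin A (the 7-hydroxy-3-aryloxycoumarin) is disconnected last, by a Perkin condensation of an aryloxyacetic acid with 2,4-dihydroxybenzaldehyde; its C3–O bond traces back to an earlier O-alkylation with a bromoacetate.
- The biaryl bond (C6 of central coumarin B to C8 of coumarin C) is disconnected by Suzuki–Miyaura coupling: a coumarin-B 6-boronate plus 8-iodo-7-(methoxymethoxy)coumarin.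
- Coumarin B comes from 5-bromo-2,4-dihydroxybenzaldehyde by Wittig olefination and lactonisation; coumarin C is bought as umbelliferone and iodinated at C8.
- Order of ring formation: pyranone of B (step 1), coumarin C purchased intact, pyranone of A (step 8), then deacetylation.

**Route**

Step 1
Reactants: 1 5-bromo-2,4-dihydroxybenzaldehyde
Product: 4 6-bromo-7-hydroxy-2H-chromen-2-one, via E-acrylate ester 2 (not isolated), via Z-acrylate ester 3 (not isolated)
Conditions: Ph3P=CHCO2Et (1.2 equiv), PhNEt2, 215 °C (reflux), N2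
Reagents that add atoms: ethyl (triphenylphosphoranylidene)acetate, CCOC(=O)C=P(c1ccccc1)(c1ccccc1)c1ccccc1
Why: Wittig olefination with the stabilised ylide gives the cinnamate, which at this temperature equilibrates from E to Z so that the ortho-OH closes the lactone with loss of ethanol (thermal lactonisation); no stereocentre is formed.

Step 2
Reactants: 4 6-bromo-7-hydroxy-2H-chromen-2-one
Product: 5 tert-butyl 2-[(6-bromo-2-oxo-2H-chromen-7-yl)oxy]acetate
Conditions: BrCH2CO2tBu, K2CO3, DMF, rt
Reagents that add atoms: tert-butyl bromoacetate, CC(C)(C)OC(=O)CBr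
Why: Williamson ether synthesis, in which the acidic 7-OH (pKa about 8) is fully deprotonated by K2CO3 and alkylated in an SN2 reaction by the primary alpha-bromo ester, the tert-butyl ester being chosen to survive the later basic coupling.

Step 3
Reactants: 5 tert-butyl 2-[(6-bromo-2-oxo-2H-chromen-7-yl)oxy]acetate
Product: 6 tert-butyl 2-{[2-oxo-6-(4,4,5,5-tetramethyl-1,3,2-dioxaborolan-2-yl)-2H-chromen-7-yl]oxy}acetate
Conditions: B2pin2, Pd(dppf)Cl2 (5 mol%), KOAc, 1,4-dioxane, 90 °C
Reagents that add atoms: bis(pinacolato)diboron, CC1(C)OB(OC1(C)C)B1OC(C)(C)C(C)(C)O1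
Why: Miyaura borylation of the aryl bromide, in which the weak base KOAc mediates transmetalation without opening the lactone or touching the tert-butyl ester.

Step 4
Reactants: 7 7-hydroxy-2H-chromen-2-one (umbelliferone)
Product: 8 7-hydroxy-8-iodo-2H-chromen-2-one
Conditions: I2, KI, 20% aq. NH3, rt
Reagents that add atoms: iodine, II
Why: electrophilic aromatic iodination of the phenoxide, which goes to C8 because that carbon, flanked by the phenoxide oxygen and the ring oxygen, is the most nucleophilic position of umbelliferone (the same site taken by Mannich and Duff reactions).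

Step 5
Reactants: 8 7-hydroxy-8-iodo-2H-chromen-2-one
Product: 9 8-iodo-7-(methoxymethoxy)-2H-chromen-2-one
Conditions: MOMCl, K2CO3, acetone, 0 °C to rt
Reagents that add atoms: chloromethyl methyl ether, COCCl
Why: O-alkylation of the phenoxide (Williamson-type acetal formation) masks the phenol as a MOM ether so that no phenoxide slows oxidative addition or interferes in the cross-coupling.

Step 6
Reactants: 6 tert-butyl 2-{[2-oxo-6-(4,4,5,5-tetramethyl-1,3,2-dioxaborolan-2-yl)-2H-chromen-7-yl]oxy}acetate; 9 8-iodo-7-(methoxymethoxy)-2H-chromen-2-one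
Product: 10 tert-butyl 2-({6-[7-(methoxymethoxy)-2-oxo-2H-chromen-8-yl]-2-oxo-2H-chromen-7-yl}oxy)acetate
Conditions: Pd(OAc)2 (5 mol%), SPhos (10 mol%), K3PO4, toluene/H2O 10:1, 90 °C
Reagents that add atoms: none
Why: Suzuki–Miyaura cross-coupling in which the doubly ortho-substituted partner is the reactive aryl iodide and the less hindered partner carries boron, with the bulky electron-rich SPhos ligand enabling transmetalation and reductive elimination to the tri-ortho-substituted biaryl.

Step 7
Reactants: 10 tert-butyl 2-({6-[7-(methoxymethoxy)-2-oxo-2H-chromen-8-yl]-2-oxo-2H-chromen-7-yl}oxy)acetate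
Product: 11 2-{[6-(7-hydroxy-2-oxo-2H-chromen-8-yl)-2-oxo-2H-chromen-7-yl]oxy}acetic acid
Conditions: TFA/CH2Cl2 1:1, H2O (5 equiv), rt
Reagents that add atoms: none
Why: acidolysis removes the tert-butyl ester (E1 loss of the tert-butyl cation) and hydrolyses the MOM acetal in one operation, while the lactones and aryl ethers are stable to acid.

Step 8
Reactants: 11 2-{[6-(7-hydroxy-2-oxo-2H-chromen-8-yl)-2-oxo-2H-chromen-7-yl]oxy}acetic acid; 12 2,4-dihydroxybenzaldehyde (1.5 equiv)
Product: 16 8-{7-[(7-acetoxy-2-oxo-2H-chromen-3-yl)oxy]-2-oxo-2H-chromen-6-yl}-2-oxo-2H-chromen-7-yl acetate, via 4-formyl-3-hydroxyphenyl acetate 13 (not isolated), via mixed anhydride 14 (not isolated), via formylphenyl ester 15 (not isolated)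
Conditions: Ac2O, NaOAc, 140 °C
Reagents that add atoms: acetic anhydride, CC(=O)OC(C)=O
Why: Perkin (Perkin–Oglialoro) condensation, in which the acid is activated as its mixed anhydride and transferred to the 2-OH of the aldehyde, the aryloxy-activated CH2 then adds intramolecularly to the formyl group and dehydration gives the 3-aryloxycoumarin with both free phenols capped as acetates.

Step 9
Reactants: 16 8-{7-[(7-acetoxy-2-oxo-2H-chromen-3-yl)oxy]-2-oxo-2H-chromen-6-yl}-2-oxo-2H-chromen-7-yl acetate
Product: 17 7-hydroxy-3-{[6-(7-hydroxy-2-oxo-2H-chromen-8-yl)-2-oxo-2H-chromen-7-yl]oxy}-2H-chromen-2-one (target)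
Conditions: HCl (cat.), MeOH/THF, 55 °C
Reagents that add atoms: none
Why: acid-catalysed transesterification (methanolysis) cleaves the two aryl acetates, while the three lactones and the enol aryl ether are stable to acid.

**Compound list**
1 | 5-bromo-2,4-dihydroxybenzaldehyde | O=Cc1cc(Br)c(O)cc1O | starting material
2 | ethyl (E)-3-(5-bromo-2,4-dihydroxyphenyl)prop-2-enoate | CCOC(=O)/C=C/c1cc(Br)c(O)cc1O | intermediate
3 | ethyl (Z)-3-(5-bromo-2,4-dihydroxyphenyl)prop-2-enoate | CCOC(=O)/C=C\c1cc(Br)c(O)cc1O | intermediate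
4 | 6-bromo-7-hydroxy-2H-chromen-2-one | O=c1ccc2cc(Br)c(O)cc2o1 | intermediate
5 | tert-butyl 2-[(6-bromo-2-oxo-2H-chromen-7-yl)oxy]acetate | CC(C)(C)OC(=O)COc1cc2oc(=O)ccc2cc1Br | intermediate
6 | tert-butyl 2-{[2-oxo-6-(4,4,5,5-tetramethyl-1,3,2-dioxaborolan-2-yl)-2H-chromen-7-yl]oxy}acetate | CC(C)(C)OC(=O)COc1cc2oc(=O)ccc2cc1B1OC(C)(C)C(C)(C)O1 | intermediate
7 | 7-hydroxy-2H-chromen-2-one (umbelliferone) | O=c1ccc2ccc(O)cc2o1 | starting material
8 | 7-hydroxy-8-iodo-2H-chromen-2-one | O=c1ccc2ccc(O)c(I)c2o1 | intermediate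
9 | 8-iodo-7-(methoxymethoxy)-2H-chromen-2-one | COCOc1ccc2ccc(=O)oc2c1I | intermediate
10 | tert-butyl 2-({6-[7-(methoxymethoxy)-2-oxo-2H-chromen-8-yl]-2-oxo-2H-chromen-7-yl}oxy)acetate | CC(C)(C)OC(=O)COc1cc2oc(=O)ccc2cc1-c1c(OCOC)ccc2ccc(=O)oc12 | intermediate
11 | 2-{[6-(7-hydroxy-2-oxo-2H-chromen-8-yl)-2-oxo-2H-chromen-7-yl]oxy}acetic acid | OC(=O)COc1cc2oc(=O)ccc2cc1-c1c(O)ccc2ccc(=O)oc12 | intermediate
12 | 2,4-dihydroxybenzaldehyde | O=Cc1ccc(O)cc1O | starting material
13 | 4-formyl-3-hydroxyphenyl acetate | CC(=O)Oc1ccc(C=O)c(O)c1 | intermediate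
14 | acetic 2-{[6-(7-acetoxy-2-oxo-2H-chromen-8-yl)-2-oxo-2H-chromen-7-yl]oxy}acetic anhydride | CC(=O)OC(=O)COc1cc2oc(=O)ccc2cc1-c1c(OC(C)=O)ccc2ccc(=O)oc12 | intermediate
15 | 5-acetoxy-2-formylphenyl 2-{[6-(7-acetoxy-2-oxo-2H-chromen-8-yl)-2-oxo-2H-chromen-7-yl]oxy}acetate | CC(=O)Oc1ccc(C=O)c(OC(=O)COc2cc3oc(=O)ccc3cc2-c2c(OC(C)=O)ccc3ccc(=O)oc23)c1 | intermediate
16 | 8-{7-[(7-acetoxy-2-oxo-2H-chromen-3-yl)oxy]-2-oxo-2H-chromen-6-yl}-2-oxo-2H-chromen-7-yl acetate | CC(=O)Oc1ccc2cc(Oc3cc4oc(=O)ccc4cc3-c3c(OC(C)=O)ccc4ccc(=O)oc34)c(=O)oc2c1 | intermediate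
17 | 7-hydroxy-3-{[6-(7-hydroxy-2-oxo-2H-chromen-8-yl)-2-oxo-2H-chromen-7-yl]oxy}-2H-chromen-2-one | O=c1ccc2cc(-c3c(O)ccc4ccc(=O)oc34)c(Oc3cc4ccc(O)cc4oc3=O)cc2o1 | target

**Totals**
Total step count: 9.
Longest linear sequence: 7 steps (steps 1, 2, 3, 6, 7, 8, 9, from compound 1). The second branch (steps 4 and 5, from compound 7) joins at step 6.

**Three steps most likely to fail, with fallbacks**

Step 6, the hindered Suzuki coupling. The risks are slow coupling to a tri-ortho-substituted biaryl and protodeboronation of the electron-rich boronate 6. The fallback changes both the nucleophilic partner and the metal; it sets out from 9 (and bromide 5), bypasses boronate 6, and comes back at 10. Iodide 9 is stannylated with hexamethylditin (Me3Sn–SnMe3) and Pd(PPh3)4 in toluene at 100 °C to give 7-(methoxymethoxy)-8-(trimethylstannyl)-2H-chromen-2-one F1. F1 is then joined to bromide 5 in a Stille coupling (Pd(PPh3)4, CuI, CsF, DMF, 60 °C) to give 10. The arylstannane does not protodemetalate under these near-neutral conditions, and the CuI/CsF combination is effective for doubly ortho-substituted partners.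

Step 8, the Perkin condensation. The risks are self-condensation of Ac2O with the aldehyde (giving 7-acetoxycoumarin) and slow acyl transfer to the chelated 2-OH. The fallback builds the same ring stepwise without Ac2O as medium; it sets out from 11 and 12 and comes back at 16. Acid 11 is O-acetylated (Ac2O, pyridine, rt, then aqueous work-up) to give 2-{[6-(7-acetoxy-2-oxo-2H-chromen-8-yl)-2-oxo-2H-chromen-7-yl]oxy}acetic acid F2. Aldehyde 12 is mono-acetylated at the non-chelated 4-OH (AcCl 1.0 equiv, Et3N, CH2Cl2, 0 °C) to give 13 as an isolated compound. F2 and 13 are esterified with EDC·HCl and DMAP in CH2Cl2 to give ester 15, which is isolated and closed by intramolecular Knoevenagel condensation (DBU, MeCN, rt to 50 °C) to give 16.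

Step 1, the thermal Wittig–lactonisation. At 215 °C the free bromoresorcinol aldehyde may tar, or the E to Z isomerisation may be incomplete. The fallback replaces olefination by an anhydride condensation; it sets out from 1 and comes back at 4. Classical Perkin coumarin synthesis on 1 (Ac2O, NaOAc, 175 °C) gives 6-bromo-2-oxo-2H-chromen-7-yl acetate F3, and acid methanolysis (HCl, MeOH, 55 °C) then gives 4.

**Further compounds**
F1 | step 6 | 7-(methoxymethoxy)-8-(trimethylstannyl)-2H-chromen-2-one | COCOc1ccc2ccc(=O)oc2c1[Sn](C)(C)C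
F2 | step 8 | 2-{[6-(7-acetoxy-2-oxo-2H-chromen-8-yl)-2-oxo-2H-chromen-7-yl]oxy}acetic acid | OC(=O)COc1cc2oc(=O)ccc2cc1-c1c(OC(C)=O)ccc2ccc(=O)oc12
F3 | step 1 | 6-bromo-2-oxo-2H-chromen-7-yl acetate | CC(=O)Oc1cc2oc(=O)ccc2cc1Br
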